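**Two percentages.** The spring flask gave less Q per Z charged than the summer flask: 32.2 % against 50.5 % at 30.0 h.

all flasks: J 10 mM; G 0.50 mM
- summer: Z 0.032 M; D 0.12 M; run made earlier
- spring: Z 0.25 M; D 0.12 M; run made earlier
- dusk: Z 2.1 M; D 0.12 M; run made earlier
- north: Z 0.030 M; D 0.120 M; time 2.0 d
- east: Z 0.10 M; D 0.120 M; time 2.0 d
- south-east: Z 0.30 M; D 0.120 M; time 2.0 d
- north-east: Z 1.0 M; D 0.120 M; time 2.0 d
- north-west: Z 2.5 M; D 0.120 M; time 2.0 d

- summer (time / h: Q / %): 3.00: 7.1; 8.00: 19.0; 15.0: 35.8; 25.0: 47.7; 30.0: 50.5
- spring (time / h: Q / %): 6.00: 14.1; 15.0: 30.4; 20.0: 33.1; 25.0: 34.9; 30.0: 32.2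
- dusk (time / h: Q / %): 3.00: 3.3; 8.00: 4.6; 15.0: 5.3; 25.0: 2.4; 30.0: 3.5

(standard deviation of a reading: 1 percentage point)

- the earlier runs were read with a standard deviation of 1 percentage point
- "hardly changes" means that all values lie within two and a half points (for a concentration: within two and a half percent of the largest)

- [Q] at the end for north, east, south-east, north-east, north-west, in this order
- the shape of the row from first to last (rises, then falls / falls all the way / rises all the way / hardly changes / falls, then rises)

**Bench rule.** At the bench I carry a percentage from one charge to the next. Summer was flattening near 50.5 %, and I assumed that level held to 2.0 d. So I reckoned [Q] at 0.0152 M for north and 0.0505 M for east.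

**The border.** The rule broke on the dusk flask. It asked for 1.06 M of Q, but dusk read 0.0735 M at 30.0 h. Spring levelled at a reading of 0.0872 M at 25.0 h. I took this as a ceiling and guessed D was the limiting reagent, though the ceiling stood lower than the D charged.

**Joining ends.** I solved both ends and joined them. Ceiling over percentage gave 0.173 M. I call this the join charge, the [Z] charged at which percentage times charge meets the ceiling. East stood below it and south-east above it. Spring then dropped 2.7 percentage points between its last two readings, a weak sign at a scatter of 1 point. I still committed to a top near the join and a gentle fall after it.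

**The forecast.** The forecast gave 0.021 M, 0.067 M, 0.085 M, 0.085 M and 0.085 M, so its shape was rises all the way. Its words were: “The row rises and then flattens, with no clear evidence of a fall.” Its north value was higher than mine, and its shape differed from mine.

**The result.** The row read 0.0147 M, 0.0475 M, 0.0562 M, 0.0499 M and 0.0481 M, so its shape was rises, then falls.

    Z + J → J + L (k = 4.50 M⁻¹ h⁻¹)
    D + G + L → G + Q (k = 6900 M⁻² h⁻¹)
    Q → X (k = 0.0200 h⁻¹)

**What ran.** The row turned at 0.17 M; my join charge, itself a reading with the scatter of its runs, was 0.173 M. North lay below the join charge: I had reckoned 0.0152 M, and the flask held 0.0147 M. North-east lay above it. There, the step from Z to L ran on, while D stood at 0 % of its charge by 1.00 d. From then to 2.00 d, in percent of the Z charged, L rose from 54.0 % to 76.5 % while Q fell from 8.06 % to 4.99 %.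

(The runs come from a simulation with constants of no real substance; the scatter is artificial.)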